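The readings are simulated with constants of no real substance; the scatter is artificial.

Z, the catalyst, turns L and Q into X in the flasks below; elm, maple and alder have been read, and larch has not.

| flask | L | Q | Z | time |
|---|---|---|---|---|
| elm | 0.300 M | 0.750 M | 0.00600 M |  |
| maple | 0.180 M | 0.630 M | 0.00600 M |  |
| alder | 0.300 M | 0.750 M | 0.00900 M |  |
| larch | 0.300 M | 3.00 M | 0.00600 M | 23 min |

- elm run (time / min: [X] / M): 3.3: 0.0693; 6.6: 0.0986; 9.9: 0.1099; 13: 0.1196; 16: 0.1268; 20: 0.1299; 23: 0.1342
- maple run (time / min: [X] / M): 3.3: 0.0537; 6.6: 0.0742; 9.9: 0.0813; 13: 0.0885; 16: 0.0954; 20: 0.0963; 23: 0.0975
- alder run (time / min: [X] / M): 3.3: 0.0894; 6.6: 0.1145; 9.9: 0.1368; 13: 0.1404; 16: 0.1451; 20: 0.1565; 23: 0.1538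

(scatter of a reading: 0.002 M)

* reaction order in [Z] at the outset, round the charge of the elm run, defined at two percent of the L turned into X
* X in the larch run at 23 min, as a share of the L charged

- Overall: L + Q -> X, with Z as catalyst.
- Constant volume, constant temperature.
- The analysis sees a species whether free or bound.
- An order is taken over about fifteen percent of the charge, up and down.

Alder repeats elm with more Z, by a ratio of 1.50, so this pair can give the order in Z, and it can do so in two ways. The first way holds time equal. At 3.3 min alder holds 0.0894 M of X and elm 0.0693 M, which reads as an order of 0.628.

The second way holds the amount made equal and compares times. By a straight line between readings, elm reaches alder's first reading at 5.56 min, while alder took 3.3 min. The time elm needs for an amount of X over the time alder needs for the same amount is the clock factor, here 1.69. It reads 1.72 at alder's second reading, so these two early readings agree. The agreement stops there: alder's third reading, 0.1368 M at 9.9 min, stands above elm's last, 0.1342 M at 23 min, which reads as a factor above 2.32, so one faster clock does not carry alder's whole curve. The first factor gives an order of 1.29.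

The two ways part, the second reading higher, and equal time is the one that cheats. Elm gains 0.0693 M in its first 3.3 min, but 0.0113 M in the same span ending at 9.9 min, with 36.6% of its L showing as X. Slowing that steep means alder, further along at any one time, has already given back part of its lead. The straight line also sets elm somewhat late on a bending curve, so the reckoning here commits to an order near one.

The forecast gives 0.62 for the order, on “a Z order of about 0.6”, and 68% for larch.

The flask gives an order of 1.1 and, in larch, 17.7%.

    Z + L → Lx + J (50.94 /M/min)
    Lx + Q → X + Z (375.0 /M/min)
    Z + J ⇌ ZJ, settled at all times (70.80 /M)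
    X + Q → G (0.03084 /M/min)

Alder's rate over elm's at one early amount made is 1.5, against the Z ratio of 1.50. The times to a quarter of the L charged give a clock factor of 1.61, beside the 1.69 read from the runs. In maple, where Q is lower as well, the rate at that early amount is 0.599 of elm's, beside its L ratio of 0.600; the apparent order in L is 0.98. Larch ends low because X reacts on with Q to G: at 23 min it holds 17.7% of its L as X, and 59.1% with that step taken away.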